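**Plan**

- Retrosynthesis: open the δ-lactone at C1–O5 and cut C2–C3, leaving a C3 aldehyde; take off the O7 octenoate. Then join the C3 aldehyde carbon and the C9 acetyl carbon as a C3=C9 double bond. Finally cut C3–C4 and C8–C9 together.
- Enabling feature: in the oxane ring O–C4–C5–C6–C7–C8, both carbons next to oxygen (C4, C8) carry a methyl on one face and a carbonyl carbon (C3, C9) on the other. With C3 and C9 joined, the oxane is the six-membered ring of an 8-oxabicyclo[3.2.1]octa-3,6-dien-2-one, the product of an oxidopyrylium–alkyne [5+2] cycloaddition.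
- Forward: furan → pyranone acetate → oxidopyrylium ylide + acetylenic sulfone gives the bicycle (oxane ring plus a temporary dihydrofuran ring). The sulfonyl group activates, directs and later shields the bridge alkene. After bridge cleavage the lactone ring is closed last.
- Stereochemistry: C4/C8 are fixed relative to each other by the bicycle. C5, C6, C7 come from three reagent attacks on the convex oxygen-bridge face (epoxidation, Wharton transposition, hydroboration). Absolute configuration comes from a catalytic kinetic resolution. C3 is set by chelation-controlled addition and C2 by anti-selective hydroboration.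

Key step: step 5

Remark: positions are named in target numbering (C1 lactone carbonyl, C2, C3, C4, C5 bearing the lactone oxygen, C6, C7, C8, C9/C10 acetyl); β is the oxane face carrying the C4 and C8 methyl groups, α the opposite face.
Remark: compounds 4–6 and 11–14 are racemic and are drawn as the enantiomer that is carried on; 2,4-dimethylfuran, trimethyl(prop-1-yn-1-yl)silane, (E)-oct-2-enoic acid and isopropenylmagnesium bromide are taken as commercial.

**Route**

Step 1
Reactants: 1 2,4-dimethylfuran; 2 acetaldehyde
Product: 4 rac-1-(3,5-dimethylfuran-2-yl)ethan-1-ol, via (3,5-dimethylfuran-2-yl)lithium 3 (not isolated)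
Conditions: n-BuLi, THF, 0 °C; then 2, −78 °C → 0 °C; then H2O
Reagents that add atoms: none
Why: α-Lithiation of the furan at its only free α-position and 1,2-addition of the furyllithium to the aldehyde; the carbinol center is destroyed in step 5, so its configuration does not matter.

Step 2
Reactants: 4 rac-1-(3,5-dimethylfuran-2-yl)ethan-1-ol
Product: 5 6-hydroxy-2,4,6-trimethyl-2H-pyran-3(6H)-one (racemic, both diastereomers)
Conditions: mCPBA, CH2Cl2, 0 °C
Reagents that add atoms: mCPBA, O=C(OO)c1cccc(Cl)c1
Why: Achmatowicz rearrangement, in which peracid oxidation opens the furan to an ene-dione that recloses through the carbinol oxygen to the pyranone lactol; both stereocenters are lost in step 5.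

Step 3
Reactants: 5 6-hydroxy-2,4,6-trimethyl-2H-pyran-3(6H)-one
Product: 6 6-acetoxy-2,4,6-trimethyl-2H-pyran-3(6H)-one (racemic, both diastereomers)
Conditions: Ac2O, DMAP (cat.), pyridine, CH2Cl2, 0 °C → rt
Reagents that add atoms: acetic anhydride, CC(=O)OC(C)=O
Why: DMAP-catalysed O-acylation of the tertiary lactol installs the leaving group needed for ylide formation; no stereocenter of consequence is formed.

Step 4
Reactants: 7 trimethyl(prop-1-yn-1-yl)silane; 8 4-methylbenzenesulfonyl chloride
Product: 9 1-methyl-4-(prop-1-yn-1-ylsulfonyl)benzene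
Conditions: AlCl3, CH2Cl2, 0 °C → rt; aqueous HCl work-up
Reagents that add atoms: none
Why: Electrophilic ipso-substitution (desilylative sulfonylation) of the alkynylsilane by the sulfonyl chloride–AlCl3 complex, assisted by the β-silyl cation, gives the acetylenic sulfone; no stereocenter.

Step 5
Reactants: 6 6-acetoxy-2,4,6-trimethyl-2H-pyran-3(6H)-one; 9 1-methyl-4-(prop-1-yn-1-ylsulfonyl)benzene
Product: 11 rac-1,3,5,7-tetramethyl-6-(4-methylbenzenesulfonyl)-8-oxabicyclo[3.2.1]octa-3,6-dien-2-one (C7 ketone, C5=C6 enone, bridge C3(sulfonyl)=C9(methyl), C4 and C8 methyls β), via 2,4,6-trimethylpyrylium-3-olate 10 (not isolated)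
Conditions: 9 (1.5 equiv), i-Pr2NEt (1.2 equiv), MeCN, 60 °C
Reagents that add atoms: none
Why: Base removes the C8 proton of 6 and acetate leaves from C4 to give the planar 3-oxidopyrylium ylide 10 (a carbonyl ylide), which adds across its termini C8 and C4 to the acetylenic sulfone in a concerted but asynchronous [5+2] (1,3-dipolar) cycloaddition. The closest known reaction type is the oxidopyrylium [5+2] cycloaddition with electron-poor alkenes and alkynes such as acrylates, propiolates and vinyl sulfones. Two rings close in the one event, the 2,5-dihydrofuran ring O–C4–C3=C9–C8 and the seven-membered carbocycle, both by intermolecular suprafacial addition of the alkyne to one face of the ylide; the C3–C4 bond joins the sulfonyl-bearing alkyne carbon to the acetoxy-bearing ring carbon. The two new fully substituted stereocenters C4 and C8 are fixed relative to each other by the bicyclic topology alone (both new C–C bonds on the α face, both methyls β), so an alkyne can give only one diastereomer, formed as the racemate. The step needs regioselectivity, which the polarization of both partners should secure: the enolate-like ylide terminus next to the oxido carbon (C8) bonds to the methyl-bearing β-carbon of the alkynyl sulfone (C9), and the sulfonyl carbon closes onto the oxocarbenium-like terminus C4. Ylide dimerization is slowed by the methyl groups on both termini, and the sulfonyl group is kept afterwards as a shield for the bridge alkene until step 11.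

Step 6
Reactants: 11 rac-bicyclic dienone sulfone
Product: 12 rac-5β,6β-epoxide of 11 (epoxide oxygen on the oxygen-bridge face)
Conditions: 30% H2O2, NaOH (aq), MeOH, 0 °C
Reagents that add atoms: hydrogen peroxide, OO
Why: Weitz–Scheffer nucleophilic epoxidation: hydroperoxide adds to the enone β-carbon C5 from the convex β face (the α face is screened by the sulfonyl-bearing bridge) and the enolate closes the epoxide on the same face, setting the C5–O bond β; the tetrasubstituted vinyl sulfone is too hindered to compete.

Step 7
Reactants: 12 rac-epoxy ketone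
Product: 14 rac-1,3,5,6-tetramethyl-7-(4-methylbenzenesulfonyl)-8-oxabicyclo[3.2.1]octa-3,6-dien-2-ol (5β-hydroxyl, C6=C7), via hydrazone of 12 13 (not isolated)
Conditions: N2H4·H2O, AcOH (cat.), MeOH, 0 °C → rt
Reagents that add atoms: none
Why: Wharton transposition: the epoxy hydrazone opens to an alkenyl diazene that loses N2, which moves the double bond to C6=C7 and leaves the former epoxide oxygen as the 5β-hydroxyl with retention.

Step 8
Reactants: 14 rac-allylic alcohol
Product: 15 the same allylic alcohol as a single enantiomer (bridgehead configuration of the target)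
Conditions: benzotetramisole (5 mol %), (EtCO)2O (0.6 equiv), i-Pr2NEt, CHCl3, 0 °C, run to slightly beyond half conversion; chromatography
Reagents that add atoms: none
Why: Acylative kinetic resolution of a 2-substituted cyclic allylic alcohol by chiral isothiourea acyl-transfer catalysis; the catalyst antipode is chosen in a test run so that the unwanted enantiomer is propionylated and 15 is recovered, which fixes the absolute configuration of C4, C5 and C8 and through them of every later center.

Step 9
Reactants: 15 allylic alcohol
Product: 16 5β-triethylsilyl ether of 15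
Conditions: Et3SiCl, imidazole, DMAP (cat.), DMF, rt
Reagents that add atoms: chlorotriethylsilane, CC[Si](Cl)(CC)CC
Why: Silylation of the only hydroxyl marks O5 (the future lactone oxygen) so that it stays distinct from O7, which appears in the next step; no stereocenter changes.

Step 10
Reactants: 16 silyl ether
Product: 18 1,3,5,7-tetramethyl-6-(4-methylbenzenesulfonyl)-4-(triethylsilyloxy)-8-oxabicyclo[3.2.1]oct-6-en-2-ol (5β-silyloxy, 6α-methyl, 7β-hydroxyl), via C7 alkylborane 17 (not isolated)
Conditions: BH3·THF, THF, 0 °C → rt; then NaOH (aq), 30% H2O2, 0 °C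
Reagents that add atoms: hydrogen peroxide, OO
Why: Hydroboration–oxidation: borane adds syn across C6=C7 from the β face with boron at the less substituted C7, so hydrogen enters C6 from β (methyl α) and oxidation with retention gives the 7β-hydroxyl; the electron-poor tetrasubstituted vinyl sulfone is inert to borane.

Step 11
Reactants: 18 hydroxy vinyl sulfone
Product: 19 1,3,5,7-tetramethyl-4-(triethylsilyloxy)-8-oxabicyclo[3.2.1]oct-6-en-2-ol (bridge now C3H=C9(methyl))
Conditions: Na/Hg (6% Na), Na2HPO4, MeOH/THF, −20 °C
Reagents that add atoms: none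
Why: Reductive desulfonylation of the vinyl sulfone by electron transfer (C–S cleavage, then protonation of the vinyl anion by methanol); the in-plane vinyl anion has no favourable path to expel the bridging oxygen, and no stereocenter changes.

Step 12
Reactants: 19 bicyclic alkene
Product: 21 6-acetyl-5-hydroxy-2,4,6-trimethyl-3-(triethylsilyloxy)oxane-2-carbaldehyde (C4: methyl β, CHO α; 5β-silyloxy; 6α-methyl; 7β-hydroxyl; C8: methyl β, acetyl α), via ozonide of 19 20 (not isolated)
Conditions: O3, CH2Cl2, −78 °C; then PPh3, −78 °C → rt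
Reagents that add atoms: ozone, [O-][O+]=O
Why: Ozonolysis of the only C=C bond with reductive work-up cleaves the temporary two-carbon bridge and unveils the C3 aldehyde and the C9 methyl ketone, both on fully substituted carbons that cannot epimerize.

Step 13
Reactants: 21 hydroxy keto aldehyde; 22 (E)-oct-2-enoic acid
Product: 23 7-O-[(E)-oct-2-enoyl] ester of 21
Conditions: 22, 2,4,6-Cl3C6H2COCl, Et3N, THF, rt; then 21, DMAP, toluene, rt
Reagents that add atoms: none
Why: Yamaguchi esterification of the only free hydroxyl (O7, equatorial in the monocyclic oxane) through the mixed anhydride under DMAP catalysis; the E-alkene and all stereocenters are untouched.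

Step 14
Reactants: 23 silyl ether ester
Product: 24 6-acetyl-3-hydroxy-2,4,6-trimethyl-5-[(E)-oct-2-enoyloxy]oxane-2-carbaldehyde (free 5β-hydroxyl)
Conditions: HF·pyridine, pyridine/THF, 0 °C
Reagents that add atoms: none
Why: Fluoride-mediated cleavage of the triethylsilyl ether frees O5 under conditions that leave the enoate, the aldehyde and the ketone intact.

Step 15
Reactants: 24 hydroxy keto aldehyde; 25 isopropenylmagnesium bromide
Product: 26 C3 allylic alcohol (3-hydroxyl as in the target, isopropenyl group = C2 with its methyl and C1 as =CH2)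
Conditions: 25 (3 equiv), THF/CH2Cl2, −78 °C; then H2O
Reagents that add atoms: none
Why: Chelation-controlled Grignard addition: the magnesium alkoxide at O5 chelates the aldehyde oxygen in a six-membered ring fused to the oxane chair and the alkenyl group attacks C3 anti to the axial C4 methyl, giving the target configuration at C3; at −78 °C the aldehyde should react before the hindered methyl ketone and the enoate.

Step 16
Reactants: 26 allylic alcohol
Product: 28 C1,C3,O5-triol (primary C1 alcohol, 2-methyl anti to 3-hydroxyl), via B-alkyl-9-BBN adduct 27 (not isolated)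
Conditions: 9-BBN (4 equiv), THF, 0 °C → rt; then NaOAc (aq), 30% H2O2, 0 °C
Reagents that add atoms: hydrogen peroxide, OO
Why: Substrate-controlled hydroboration of a 2-substituted allylic alcohol with 9-BBN: the borane attacks the 1,1-disubstituted alkene anti to the bulky C4 substituent in the conformer with the carbinol C–H eclipsing the double bond, giving the 2,3-anti relationship of the target, and oxidation gives the primary alcohol.

Step 17
Reactants: 28 triol
Product: 31 botcinin K, via hydroxy aldehyde 29 (not isolated), via lactol 30 (not isolated)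
Conditions: TEMPO (0.2 equiv), PhI(OAc)2 (2.5 equiv), CH2Cl2, rt
Reagents that add atoms: none
Why: TEMPO/PhI(OAc)2 oxidative lactonization: the primary alcohol is oxidized selectively to the aldehyde, which O5 traps as the six-membered lactol that is oxidized on to the trans-fused δ-lactone, leaving the secondary C3 hydroxyl free and every stereocenter untouched.

**Compound list**

1 | 2,4-dimethylfuran | Cc1cc(C)co1 | starting material
2 | acetaldehyde | CC=O | starting material
3 | (3,5-dimethylfuran-2-yl)lithium | [Li]c1oc(C)cc1C | intermediate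
4 | rac-1-(3,5-dimethylfuran-2-yl)ethan-1-ol | CC(O)c1oc(C)cc1C | intermediate
5 | 6-hydroxy-2,4,6-trimethyl-2H-pyran-3(6H)-one (racemic diastereomer mixture) | CC1OC(C)(O)C=C(C)C1=O | intermediate
6 | 6-acetoxy-2,4,6-trimethyl-2H-pyran-3(6H)-one (racemic diastereomer mixture) | CC1OC(C)(OC(C)=O)C=C(C)C1=O | intermediate
7 | trimethyl(prop-1-yn-1-yl)silane | CC#C[Si](C)(C)C | starting material
8 | 4-methylbenzenesulfonyl chloride | Cc1ccc(cc1)S(Cl)(=O)=O | starting material
9 | 1-methyl-4-(prop-1-yn-1-ylsulfonyl)benzene | CC#CS(=O)(=O)c1ccc(C)cc1 | intermediate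
10 | 2,4,6-trimethylpyrylium-3-olate | Cc1cc(C)c([O-])c(C)[o+]1 | intermediate
11 | rac-1,3,5,7-tetramethyl-6-(4-methylbenzenesulfonyl)-8-oxabicyclo[3.2.1]octa-3,6-dien-2-one | C[C@@]12C=C(C)C(=O)[C@@](C)(O1)C(C)=C2S(=O)(=O)c1ccc(C)cc1 | intermediate
12 | rac-5β,6β-epoxide of 11 | C[C@@]12[C@H]3O[C@@]3(C)C(=O)[C@@](C)(O1)C(C)=C2S(=O)(=O)c1ccc(C)cc1 | intermediate
13 | hydrazone of 12 | C[C@@]12[C@H]3O[C@@]3(C)C(=NN)[C@@](C)(O1)C(C)=C2S(=O)(=O)c1ccc(C)cc1 | intermediate
14 | rac-1,3,5,6-tetramethyl-7-(4-methylbenzenesulfonyl)-8-oxabicyclo[3.2.1]octa-3,6-dien-2-ol (hydroxyl exo, 5β) | C[C@@]12[C@@H](O)C(C)=C[C@@](C)(O1)C(C)=C2S(=O)(=O)c1ccc(C)cc1 | intermediate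
15 | the same alcohol, single enantiomer shown | C[C@@]12[C@@H](O)C(C)=C[C@@](C)(O1)C(C)=C2S(=O)(=O)c1ccc(C)cc1 | intermediate
16 | 5β-triethylsilyl ether of 15 | C[C@@]12[C@@H](O[Si](CC)(CC)CC)C(C)=C[C@@](C)(O1)C(C)=C2S(=O)(=O)c1ccc(C)cc1 | intermediate
17 | C7 β-alkylborane from 16 | C[C@@]12[C@@H](O[Si](CC)(CC)CC)[C@H](C)[C@@H](B)[C@@](C)(O1)C(C)=C2S(=O)(=O)c1ccc(C)cc1 | intermediate
18 | 1,3,5,7-tetramethyl-6-(4-methylbenzenesulfonyl)-4-(triethylsilyloxy)-8-oxabicyclo[3.2.1]oct-6-en-2-ol (5β-OSi, 6α-Me, 7β-OH) | C[C@@]12[C@@H](O[Si](CC)(CC)CC)[C@H](C)[C@@H](O)[C@@](C)(O1)C(C)=C2S(=O)(=O)c1ccc(C)cc1 | intermediate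
19 | 1,3,5,7-tetramethyl-4-(triethylsilyloxy)-8-oxabicyclo[3.2.1]oct-6-en-2-ol (same configuration) | C[C@@]12[C@@H](O[Si](CC)(CC)CC)[C@H](C)[C@@H](O)[C@@](C)(O1)C(C)=C2 | intermediate
20 | ozonide of 19 (trioxolane carbons not specified) | C[C@@]12[C@@H](O[Si](CC)(CC)CC)[C@H](C)[C@@H](O)[C@@](C)(O1)C3(C)OOC2O3 | intermediate
21 | 6-acetyl-5-hydroxy-2,4,6-trimethyl-3-(triethylsilyloxy)oxane-2-carbaldehyde | O=C[C@@]1(C)O[C@@](C)(C(C)=O)[C@H](O)[C@@H](C)[C@@H]1O[Si](CC)(CC)CC | intermediate
22 | (E)-oct-2-enoic acid | CCCCC/C=C/C(=O)O | starting material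
23 | 7-O-[(E)-oct-2-enoyl] ester of 21 | O=C[C@@]1(C)O[C@@](C)(C(C)=O)[C@H](OC(=O)/C=C/CCCCC)[C@@H](C)[C@@H]1O[Si](CC)(CC)CC | intermediate
24 | 6-acetyl-3-hydroxy-2,4,6-trimethyl-5-[(E)-oct-2-enoyloxy]oxane-2-carbaldehyde | O=C[C@@]1(C)O[C@@](C)(C(C)=O)[C@H](OC(=O)/C=C/CCCCC)[C@@H](C)[C@@H]1O | intermediate
25 | isopropenylmagnesium bromide | CC(=C)[Mg]Br | starting material
26 | C3 allylic alcohol from 24 | C=C(C)[C@H](O)[C@@]1(C)O[C@@](C)(C(C)=O)[C@H](OC(=O)/C=C/CCCCC)[C@@H](C)[C@@H]1O | intermediate
27 | B-alkyl-9-BBN adduct of 26 | B1(C2CCCC1CCC2)C[C@H](C)[C@H](O)[C@@]3(C)O[C@@](C)(C(C)=O)[C@H](OC(=O)/C=C/CCCCC)[C@@H](C)[C@@H]3O | intermediate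
28 | C1,C3,O5-triol | OC[C@H](C)[C@H](O)[C@@]1(C)O[C@@](C)(C(C)=O)[C@H](OC(=O)/C=C/CCCCC)[C@@H](C)[C@@H]1O | intermediate
29 | C1 aldehyde from 28 | O=C[C@H](C)[C@H](O)[C@@]1(C)O[C@@](C)(C(C)=O)[C@H](OC(=O)/C=C/CCCCC)[C@@H](C)[C@@H]1O | intermediate
30 | C1 lactol (anomeric carbon not specified) | CCCCC/C=C/C(=O)O[C@@H]1[C@@H](C)[C@@H]2OC(O)[C@H](C)[C@H](O)[C@@]2(C)O[C@@]1(C)C(C)=O | intermediate
31 | botcinin K ((2R,3S,4R,5S,6S,7R,8R) in target numbering) | CCCCC/C=C/C(=O)O[C@@H]1[C@@H](C)[C@@H]2OC(=O)[C@H](C)[C@H](O)[C@@]2(C)O[C@@]1(C)C(C)=O | target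

**Step count**

Total: 17 steps. Longest linear sequence: 16 steps (steps 1–3 and 5–17 from 2,4-dimethylfuran; step 4 is a one-step branch).

**Steps most likely to fail, with fallbacks**

Step 5. The bond between two fully substituted carbons (C8–C9) may form too slowly, so that base-induced isomerization of the acetylenic sulfone or amine addition to it consumes the acceptor first. The fallback reverses the polarity of the two-carbon partner. It sets out again from 6 and uses the electron-rich, base-stable 1-methyl-4-(prop-1-yn-1-ylsulfanyl)benzene F1, made from commercial 1-propynylmagnesium bromide and bis(4-methylphenyl) disulfide in THF. With i-Pr2NEt in MeCN at 80 °C the ambiphilic ylide 10 should add to it with the same orientation (substituent-bearing carbon next to the bridgehead remote from the ketone), giving rac-1,3,5,7-tetramethyl-6-[(4-methylphenyl)sulfanyl]-8-oxabicyclo[3.2.1]octa-3,6-dien-2-one F2. Oxidation at sulfur with mCPBA (2.2 equiv, CH2Cl2, 0 °C), which spares the electron-poor enone, returns the route to 11.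

Step 7. Hydrazone formation at a ketone flanked by two fully substituted carbons may be too slow, so that the epoxy ketone decomposes under the basic conditions before the transposition. The fallback sets out from 12. Reduction with NaBH4 and CeCl3·7H2O in MeOH gives the epoxy alcohol F3 (configuration at C7 immaterial), and Ac2O/pyridine/DMAP gives the epoxy acetate F4. Cp2TiCl (from Cp2TiCl2 and Zn dust, THF, rt) then opens the epoxide homolytically at the more substituted C6. A second equivalent of the trivalent titanium reagent reduces the tertiary radical, and the organotitanium eliminates the C7 acetate. This forms C6=C7 and leaves the C5 oxygen in place, returning to 14.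

Step 8. Acyl transfer to this hindered carbinol may show too small a rate difference between the enantiomers, so that neither recovered alcohol nor ester is obtained enantiopure. The fallback is a classical resolution that sets out from 14. Esterification with (S)-2-methoxy-2-phenylacetic acid (DCC, DMAP, CH2Cl2) gives two diastereomeric esters that are separated by chromatography or crystallization. The ester of the wanted enantiomer, the (S)-2-methoxy-2-phenylacetate of 15 F5, is cleaved with K2CO3 in MeOH, returning to 15.

Further compounds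
F1 | step 5 | 1-methyl-4-(prop-1-yn-1-ylsulfanyl)benzene | CC#CSc1ccc(C)cc1
F2 | step 5 | rac-1,3,5,7-tetramethyl-6-[(4-methylphenyl)sulfanyl]-8-oxabicyclo[3.2.1]octa-3,6-dien-2-one | C[C@@]12C=C(C)C(=O)[C@@](C)(O1)C(C)=C2Sc1ccc(C)cc1
F3 | step 7 | rac-epoxy alcohol from reduction of 12 (C7 carbinol configuration not specified) | C[C@@]12[C@H]3O[C@@]3(C)C(O)[C@@](C)(O1)C(C)=C2S(=O)(=O)c1ccc(C)cc1
F4 | step 7 | rac-epoxy acetate from F3 | C[C@@]12[C@H]3O[C@@]3(C)C(OC(C)=O)[C@@](C)(O1)C(C)=C2S(=O)(=O)c1ccc(C)cc1
F5 | step 8 | (S)-2-methoxy-2-phenylacetate of 15 | C[C@@]12[C@@H](OC(=O)[C@@H](OC)c3ccccc3)C(C)=C[C@@](C)(O1)C(C)=C2S(=O)(=O)c1ccc(C)cc1
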